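The numbers in the tables are calculated for substances that don't exist; scatter was added.

The target is the product you want, and the isomer of the product also comes out of the solid substrate. The gas is held, so keep the books on the solid substrate, the limiting reagent.

| flask | solid substrate | gas | temperature | remark | time |
|---|---|---|---|---|---|
| maple | 0.50 M | 200 mM (held) | 45 °C | run made earlier |  |
| north-east | 1.0 M | 200 mM (held) | 45 °C |  | 15 h |
| south-west | 1.0 M | 200 mM (held) | 60 °C |  | 15 h |

- maple (time / h: target / %, isomer of the product / %): 0.333: 0, 0; 0.667: 0, 0; 1.00: 1, 0; 1.50: 1, 5; 2.50: 0, 3; 5.00: 4, 13

(each reading ± 1.5 percentage points)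

- the flask with the highest share of target in all that became target or isomer of the product ("all alike" if they lie within 1.5 percentage points) (north-east / south-west / all alike)
- share of target in all that became target or isomer of the product, north-east
- share of target in all that became target or isomer of the product, south-west

- as a solid, counted per litre of solution: solid substrate
- at the start none of the gas is in solution
- at the start none of the solid substrate is in solution
- what has only dissolved of solid substrate counts as not reacted
- the earlier runs do not show what temperature does; that part of a forecast is a guess

The last entry of the maple run, at 5.00 h, reads: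

charged: 100%
target: 4%
isomer of the product: 13%
in neither: 83.0%

One row is noisy, so add up every maple reading. That gives 6.00% for the target and 21.0% for the isomer of the product.

s = c(target) / (c(target) + c(isomer of the product)) = 22.2%

This s, the target's share of what reached either product, is the selectivity as read. The scatter of the readings carries over to it as:

w = ±11 percentage points

So s spans 11.2% to 33.2%. An even split, a share of 0.5, is the zero of this scale, and s lies 2.53 widths w below it. My own reckoning carries s unchanged to both flasks. That band is much wider than the margin of 1.5 points, and what temperature does remains a guess.

The forecast says all alike, with 21% (10% to 35%) for north-east and 20% (7% to 38%) for south-west, holding that “doubling the charge should barely change the selectivity”. It puts the uncertainty of its pooled share at roughly 7 points; I put it at 11 points.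

The flasks give 13.9% in north-east and 22.5% in south-west, so the answer is south-west.

    starting material ⇌ tautomer (K = 1.90, k = 6.10 × 10⁻⁴ min⁻¹, Ea = 105 kJ mol⁻¹, ΔH = −34.0 kJ mol⁻¹)
    gas ⇌ reagent, rate k2*(csat - [reagent]) (kL = 0.0940 min⁻¹)
    starting material + reagent → isomer of the product (k = 0.0110 M⁻¹ min⁻¹, Ea = 78.0 kJ mol⁻¹)
    solid substrate ⇌ starting material, rate k4*(cs4 - [starting material]) while solid is left; crystals form when [starting material] > cs4 (solubility = 0.920 M, k = 0.00870 min⁻¹)
    reagent + tautomer → target (k = 0.170 M⁻¹ min⁻¹, Ea = 68.0 kJ mol⁻¹)
    starting material → decomposition product (k = 7.60 × 10⁻⁷ min⁻¹, Ea = 123 kJ mol⁻¹)
    (constants at 60 °C)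

North-east stands 0.755 widths w under s, and south-west lies about on it. In north-east, half of the turnover up to 15.0 h was done by 1.49 h for the dissolving of the solid substrate and by 7.70 h for the making of the isomer of the product, with starting material at 80.4% and tautomer at 0.775% at 7.50 h. At 15.0 h north-east held 59.4% starting material, 5.55% target and 34.4% isomer of the product.

Now read north-east at 4.0 h: s offers 22.2%, with its band reaching down to 11.2%. The computed share there is 8.93%, below the band.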